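Ring A is disconnected across C1–C2 and C5–C6. C1 (carboxyl) and C6 (pentyl) come from an oct-2-ynoate; the C2(OH)–C3(H)–C4(O-acyl)–C5(H) array comes from an acetoacetate-derived ketene-acetal diene whose oxygen destined for C4 already carries the ring B acyl group. One Diels–Alder/aromatisation should therefore build ring A with all four substituents placed and the depside ester already in position. The precursor is the silyl ketene acetal of the enol ester between methyl acetoacetate and 3-chloro-2,4-dimethoxy-6-pentylbenzoic acid. Ring B travels as its dimethyl ether, so that the hindered acid can be activated as its chloride; its C2 methyl ether is cleaved last under chelation control.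

Key step: step 6

Remark on the chemistry: enol ester 8 and diene 10 are carried as E/Z mixtures, since both geometries converge on the same aromatic ring; 1 is taken as the commercial dimethyl ether of olivetol.

Step 1
Reactants: 1 1,3-dimethoxy-5-pentylbenzene
Product: 3 2-chloro-1,3-dimethoxy-5-pentylbenzene, via aryllithium 2 (not isolated)
Conditions: n-BuLi, THF, 0 °C to rt; then C2Cl6, −78 °C to rt
Reagents that add atoms: hexachloroethane ClC(Cl)(Cl)C(Cl)(Cl)Cl
Why: Directed ortho-metalation occurs at the one ring carbon flanked by both methoxy groups, and electrophilic chlorination of aryllithium 2 by hexachloroethane should place the chlorine between the two oxygens without ambiguity.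

Step 2
Reactants: 3 2-chloro-1,3-dimethoxy-5-pentylbenzene
Product: 5 3-chloro-2,4-dimethoxy-6-pentylbenzoic acid, via aryllithium 4 (not isolated)
Conditions: s-BuLi, TMEDA, THF, −78 to −40 °C; then CO2, −78 °C to rt; 1 M HCl
Reagents that add atoms: carbon dioxide O=C=O
Why: A second methoxy-directed ortho-metalation followed by carboxylation can give only one acid, because the two remaining ring C–H positions of symmetrical 3 are equivalent.

Step 3
Reactants: 5 3-chloro-2,4-dimethoxy-6-pentylbenzoic acid; 6 methyl acetoacetate
Product: 8 methyl 3-[(3-chloro-2,4-dimethoxy-6-pentylbenzoyl)oxy]but-2-enoate (E/Z mixture), via acid chloride 7 (not isolated)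
Conditions: (COCl)2, DMF (cat.), CH2Cl2, 0 °C to rt, evaporate; then 6, Et3N, CH2Cl2, 0 °C to rt
Reagents that add atoms: none
Why: Enol ester formation by O-acylation of a β-keto ester under amine base: the triethylammonium enolate of 6 should react through oxygen with the ionisation-prone aroyl chloride 7, whose di-ortho-substituted carbonyl disfavours C-acylation, and the ring B methyl ethers are inert to oxalyl chloride.

Step 4
Reactants: 8 methyl 3-[(3-chloro-2,4-dimethoxy-6-pentylbenzoyl)oxy]but-2-enoate
Product: 10 4-methoxy-4-[(trimethylsilyl)oxy]buta-1,3-dien-2-yl 3-chloro-2,4-dimethoxy-6-pentylbenzoate (E/Z mixture), via lithium dienolate 9 (not isolated)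
Conditions: Me3SiCl, THF, −78 °C; LiN(iPr)2 added (in situ quench), −78 to 0 °C; pentane, filtration; used crude
Reagents that add atoms: chlorotrimethylsilane C[Si](C)(C)Cl
Why: Kinetic γ-deprotonation of the crotonate and O-silylation of the ester dienolate is the standard entry to vinylketene silyl acetals from β-oxygenated crotonates, and here trapping by Me3SiCl already present, together with the shielded aroate carbonyl, should keep the enol ester intact.

Step 5
Reactants: 11 hept-1-yne; 12 di-tert-butyl dicarbonate
Product: 14 tert-butyl oct-2-ynoate, via heptynyllithium 13 (not isolated)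
Conditions: n-BuLi, THF, −78 °C; then 12, −78 to 0 °C
Reagents that add atoms: none
Why: Alkoxycarbonylation of a lithium acetylide with Boc2O is a standard one-step route to tert-butyl alk-2-ynoates.

Step 6
Reactants: 10 4-methoxy-4-[(trimethylsilyl)oxy]buta-1,3-dien-2-yl 3-chloro-2,4-dimethoxy-6-pentylbenzoate; 14 tert-butyl oct-2-ynoate
Product: 16 tert-butyl 4-[(3-chloro-2,4-dimethoxy-6-pentylbenzoyl)oxy]-2-hydroxy-6-pentylbenzoate, via cycloadduct 15 (not isolated)
Conditions: 10 (1.5–2 equiv), toluene, 110–130 °C, sealed tube; then 1 M HCl, THF, 0 °C
Reagents that add atoms: none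
Why: The ketene-acetal terminus polarises diene 10 so that its CH2 carbon (future C5) attacks the pentyl-bearing β-carbon of ynoate 14 (future C6) while the acetal carbon (future C2) bonds to the α-carbon (future C1), in a concerted but asynchronous thermal [4+2] cycloaddition. The closest known reaction type is the Diels–Alder benzannulation of 1,1,3-trioxygenated butadienes with acetylenic esters, which gives 2,4-dioxygenated 6-alkylbenzoates; the untested element is the aroyl group on the diene oxygen in place of alkyl or silyl, which lowers the diene HOMO and is why heat and an excess of diene are planned. Ring A is closed by intermolecular [4+2] cycloaddition, both new σ-bonds (C1–C2 and C5–C6) forming in one event to give 1,4-cyclohexadiene 15. The single sp3 acetal centre of 15 is racemic and disappears when the silyl mixed ketal collapses on acidic work-up with loss of methanol and tautomerisation to the C2 phenol, so no stereocentre needs control. The step needs regioselectivity, secured by the matched polarisation of the 1,1-dioxygenated diene and the ynoate β-carbon, and survival of the enol ester, secured by the di-ortho-substituted ring B carbonyl that resists acyl transfer to the liberated phenol or methanol. Should part of the adduct collapse by loss of silanol to the ring A C2 methyl ether, that ether lies ortho to the ester and should be cleaved in step 7 as well, so both modes converge.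

Step 7
Reactants: 16 tert-butyl 4-[(3-chloro-2,4-dimethoxy-6-pentylbenzoyl)oxy]-2-hydroxy-6-pentylbenzoate
Product: 17 4-[(3-chloro-2-hydroxy-4-methoxy-6-pentylbenzoyl)oxy]-2-hydroxy-6-pentylbenzoic acid (target CNP0310773.0)
Conditions: BCl3, CH2Cl2, −78 to 0 °C; then H2O
Reagents that add atoms: none
Why: Chelation-controlled ether cleavage: BCl3 held by the ring B ester carbonyl should remove only the neighbouring C2 methyl group, leaving the unchelated C4 methoxy group, the aryl chloride and the hindered depside ester untouched, while the same Lewis acid ionises the tert-butyl ester to the free acid.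

Compound list
1 | 1,3-dimethoxy-5-pentylbenzene (olivetol dimethyl ether) | CCCCCc1cc(OC)cc(OC)c1 | starting material
2 | (2,6-dimethoxy-4-pentylphenyl)lithium | [Li]c1c(OC)cc(CCCCC)cc1OC | intermediate
3 | 2-chloro-1,3-dimethoxy-5-pentylbenzene | CCCCCc1cc(OC)c(Cl)c(OC)c1 | intermediate
4 | (3-chloro-2,4-dimethoxy-6-pentylphenyl)lithium | [Li]c1c(CCCCC)cc(OC)c(Cl)c1OC | intermediate
5 | 3-chloro-2,4-dimethoxy-6-pentylbenzoic acid | CCCCCc1cc(OC)c(Cl)c(OC)c1C(=O)O | intermediate
6 | methyl acetoacetate | CC(=O)CC(=O)OC | starting material
7 | 3-chloro-2,4-dimethoxy-6-pentylbenzoyl chloride | CCCCCc1cc(OC)c(Cl)c(OC)c1C(Cl)=O | intermediate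
8 | methyl 3-[(3-chloro-2,4-dimethoxy-6-pentylbenzoyl)oxy]but-2-enoate (E/Z mixture) | CCCCCc1cc(OC)c(Cl)c(OC)c1C(=O)OC(C)=CC(=O)OC | intermediate
9 | lithium 3-[(3-chloro-2,4-dimethoxy-6-pentylbenzoyl)oxy]-1-methoxybuta-1,3-dien-1-olate | C=C(OC(=O)c1c(CCCCC)cc(OC)c(Cl)c1OC)C=C(OC)O[Li] | intermediate
10 | 4-methoxy-4-[(trimethylsilyl)oxy]buta-1,3-dien-2-yl 3-chloro-2,4-dimethoxy-6-pentylbenzoate (E/Z mixture) | C=C(OC(=O)c1c(CCCCC)cc(OC)c(Cl)c1OC)C=C(OC)O[Si](C)(C)C | intermediate
11 | hept-1-yne | CCCCCC#C | starting material
12 | di-tert-butyl dicarbonate | CC(C)(C)OC(=O)OC(=O)OC(C)(C)C | starting material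
13 | hept-1-yn-1-yllithium | CCCCCC#C[Li] | intermediate
14 | tert-butyl oct-2-ynoate | CCCCCC#CC(=O)OC(C)(C)C | intermediate
15 | tert-butyl 4-[(3-chloro-2,4-dimethoxy-6-pentylbenzoyl)oxy]-6-methoxy-2-pentyl-6-[(trimethylsilyl)oxy]cyclohexa-1,4-diene-1-carboxylate (racemic) | CCCCCC1=C(C(=O)OC(C)(C)C)C(OC)(O[Si](C)(C)C)C=C(OC(=O)c2c(CCCCC)cc(OC)c(Cl)c2OC)C1 | intermediate
16 | tert-butyl 4-[(3-chloro-2,4-dimethoxy-6-pentylbenzoyl)oxy]-2-hydroxy-6-pentylbenzoate | CCCCCc1cc(OC(=O)c2c(CCCCC)cc(OC)c(Cl)c2OC)cc(O)c1C(=O)OC(C)(C)C | intermediate
17 | 4-[(3-chloro-2-hydroxy-4-methoxy-6-pentylbenzoyl)oxy]-2-hydroxy-6-pentylbenzoic acid | CCCCCc1cc(OC(=O)c2c(CCCCC)cc(OC)c(Cl)c2O)cc(O)c1C(=O)O | target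

Total steps: 7. Longest linear sequence: 6 (steps 1, 2, 3, 4, 6, 7); step 5 is a one-step side branch.

Steps most likely to fail

Step 6. The aroyloxy diene may be too electron-poor to engage the β-alkyl ynoate before it is desilylated or dimerises, or the enol ester may be transferred during heating. The fallback forms the depside bond last. It sets out from ynoate 14 and, for the acyl part, from acid 5 through its chloride 7. Heating 14 with commercial 1-methoxy-1,3-bis(trimethylsilyloxy)buta-1,3-diene (toluene, 110–130 °C; then 1 M HCl) should give tert-butyl 2,4-dihydroxy-6-pentylbenzoate F1 by the established benzannulation of bis-silyloxy dienes with alkynoates. Acylation of F1 with 7 (pyridine, CH2Cl2, 0 °C to rt) should take place at the free 4-hydroxyl, the 2-hydroxyl being held in a hydrogen bond to the ester, and gives 16, where the route resumes.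

Step 4. The lithium dienolate may expel the aroate, or the amide base may attack the enol ester, before silylation takes place. The fallback avoids any lithium amide and sets out from acid 5. Markovnikov addition of 5 to the terminal alkyne of commercial methyl but-3-ynoate ([RuCl2(p-cymene)]2, tri(2-furyl)phosphine, Na2CO3, toluene, 50 °C) should give the deconjugated enol ester methyl 3-[(3-chloro-2,4-dimethoxy-6-pentylbenzoyl)oxy]but-3-enoate F2. Its α-methylene, activated by both the ester and the vinyl group, should be silylated under soft enolisation (Et3N, Me3SiOSO2CF3, Et2O, 0 °C), which returns to diene 10.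

Step 2. Metalation at the crowded position beside the pentyl chain may be slow, with benzylic deprotonation competing. The fallback replaces deprotonation by halogen–metal exchange and sets out from 3. Bromination with N-bromosuccinimide (MeCN, 0 °C to rt) should give a single monobromide, 1-bromo-3-chloro-2,4-dimethoxy-6-pentylbenzene F3, because the two free ring positions are equivalent. Bromine–lithium exchange (n-BuLi, THF, −78 °C) then generates aryllithium 4 regiospecifically, and the CO2 quench with HCl work-up returns to acid 5.

Further compounds
F1 | step 6 | tert-butyl 2,4-dihydroxy-6-pentylbenzoate | CCCCCc1cc(O)cc(O)c1C(=O)OC(C)(C)C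
F2 | step 4 | methyl 3-[(3-chloro-2,4-dimethoxy-6-pentylbenzoyl)oxy]but-3-enoate | C=C(CC(=O)OC)OC(=O)c1c(CCCCC)cc(OC)c(Cl)c1OC
F3 | step 2 | 1-bromo-3-chloro-2,4-dimethoxy-6-pentylbenzene | CCCCCc1cc(OC)c(Cl)c(OC)c1Br
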